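**Plan**
- Cuts: the depsidone ester C(=O)–O and diaryl ether C–O bonds (union of rings A and B), the ring A benzylic C–C(=O) bond, and, in the spiro unit, the tetrahydropyran C3'–C4' and O1'–C6' bonds and the spiro C–O(lactone) bond.
- Enabling feature: the spiro carbon C2' is at ketone level and sits between the ring CH2 (C3') and the ring oxygen O1'. With a temporary CO2Me on C3', the C3'–C2'–O1' triad is a β-keto ester enolate (a C,O-dinucleophile). The C4'–C5'–C6'(CH3) triad is the cyclic sulfate of (S)-butane-1,3-diol (a 1,3-dielectrophile).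
- Ring B, forward: methyl orsellinate is benzylated, brominated, carboxylated at the benzylic methyl and homologated to the β-keto ester; a [3+3] annulation closes the dihydropyran; saponification, decarboxylation and acid close the spiro lactone; Br is then changed to OH.
- Ring A, forward: C–H borylation/oxidation, O-methylation, lateral acylation, ketal, benzyl ester. Union: Ullmann ether, hydrogenolysis, seven-membered lactonisation, deketalisation.
- Stereochemistry: C6' (R) comes from SN2 inversion of the (S) secondary sulfate; the spiro centre (S) is the anomerically favoured epimer for an (R)-6'-methyl group and is set by acid equilibration.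

Key step: step 6

**Route**

Step 1
Reactants: 1 methyl 2,4-dihydroxy-6-methylbenzoate (methyl orsellinate)
Product: 2 methyl 2,4-bis(benzyloxy)-6-methylbenzoate
Conditions: BnBr, K2CO3, DMF, 70 °C
Reagents that add atoms: benzyl bromide, BrCc1ccccc1
Why: Williamson O-benzylation of both phenols (the chelated 2-OH needs DMF and heat); the benzyl ethers survive LDA, base and acid and are removed by hydrogenolysis late in the route.

Step 2
Reactants: 2 methyl 2,4-bis(benzyloxy)-6-methylbenzoate
Product: 3 methyl 4,6-bis(benzyloxy)-3-bromo-2-methylbenzoate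
Conditions: NBS, MeCN, 0 °C to rt, dark
Reagents that add atoms: N-bromosuccinimide, O=C1CCC(=O)N1Br
Why: Electrophilic aromatic bromination should go para to the 2-benzyloxy group (next to the methyl group) and not to the crowded position between the two ethers, as with orcinol diethers; this bromine marks the later ether oxygen of ring B.

Step 3
Reactants: 3 methyl 4,6-bis(benzyloxy)-3-bromo-2-methylbenzoate
Product: 4 2-[3,5-bis(benzyloxy)-2-bromo-6-(methoxycarbonyl)phenyl]acetic acid
Conditions: LDA (2.2 equiv), THF, −78 °C; CO2; 1 M HCl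
Reagents that add atoms: carbon dioxide, O=C=O
Why: Ester-directed lateral (benzylic) lithiation of an o-toluate and carboxylation give the homophthalic half ester; the second equivalent of base is taken up by the acidic product.

Step 4
Reactants: 4 2-[3,5-bis(benzyloxy)-2-bromo-6-(methoxycarbonyl)phenyl]acetic acid
Product: 6 methyl 4-[3,5-bis(benzyloxy)-2-bromo-6-(methoxycarbonyl)phenyl]-3-oxobutanoate, via acyl Meldrum's acid 5 (not isolated)
Conditions: Meldrum's acid, DCC, DMAP (cat.), CH2Cl2, 0 °C to rt; filter; MeOH, 65 °C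
Reagents that add atoms: Meldrum's acid (2,2-dimethyl-1,3-dioxane-4,6-dione), CC1(C)OC(=O)CC(=O)O1; methanol, CO
Why: C-acylation of Meldrum's acid by the carbodiimide-activated arylacetic acid and methanolysis through the acylketene give the β-keto ester; the new ester is the temporary activating group that makes the future C3' the most acidic carbon.

Step 5
Reactants: 7 (S)-butane-1,3-diol
Product: 9 (4S)-4-methyl-1,3,2-dioxathiane 2,2-dioxide, via cyclic sulfite 8 (not isolated)
Conditions: SOCl2, CH2Cl2, 0 °C to rt; then RuCl3 (cat.), NaIO4, MeCN/H2O, 0 °C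
Reagents that add atoms: thionyl chloride, O=S(Cl)Cl; sodium periodate, [Na+].[O-]I(=O)(=O)=O
Why: Cyclic sulfite formation and ruthenium-catalysed periodate oxidation give the cyclic sulfate; no C–O bond is broken, so the stereocentre is untouched.

Step 6
Reactants: 6 methyl 4-[3,5-bis(benzyloxy)-2-bromo-6-(methoxycarbonyl)phenyl]-3-oxobutanoate; 9 (4S)-4-methyl-1,3,2-dioxathiane 2,2-dioxide
Product: 11 methyl (6R)-2-{[3,5-bis(benzyloxy)-2-bromo-6-(methoxycarbonyl)phenyl]methyl}-6-methyl-5,6-dihydro-4H-pyran-3-carboxylate, via sulfate monoester 10 (not isolated)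
Conditions: Cs2CO3 (2.5 equiv), DMF, 0 °C to rt, then 60 °C
Reagents that add atoms: none
Why: Cs2CO3 deprotonates 6 at the carbon between the ketone and the added ester (the future C3'), and this enolate opens the cyclic sulfate by SN2 attack at its primary carbon, which forms the C3'–C4' bond and leaves the secondary alkyl sulfate 10; the re-formed enolate then displaces the sulfate through oxygen in a 6-exo-tet closure, which forms the O1'–C6' bond and the dihydropyran ring. The closest known reaction type is the tandem C-alkylation/O-alkylation of β-keto esters with 1,3-dihalopropanes to 5,6-dihydro-4H-pyran-3-carboxylates, combined with the double displacement chemistry of cyclic sulfates. The only ring closed is the six-membered oxygen heterocycle, by O-alkylation; closure through carbon would need a 4-exo-tet cyclobutane formation and should not compete. The C6' stereocentre is set by inversion at the secondary carbon of the (S)-configured sulfate and is therefore (R); C3' becomes sp2, so no second stereocentre has to be controlled here. The step needs alkylation at C3' and not at the benzylic carbon (secured by the extra ester, which makes C3'–H the most acidic), attack at the primary and not the secondary carbon of 9 (sterics), and no Claisen-type attack of the stabilised enolate on the benzoate (which is flanked by two ortho substituents).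

Step 7
Reactants: 11 methyl (6R)-2-{[3,5-bis(benzyloxy)-2-bromo-6-(methoxycarbonyl)phenyl]methyl}-6-methyl-5,6-dihydro-4H-pyran-3-carboxylate
Product: 13 (3S,6'R)-6,8-bis(benzyloxy)-5-bromo-6'-methyl-3',4',5',6'-tetrahydrospiro[isochromane-3,2'-pyran]-1-one, via diacid 12 (not isolated)
Conditions: KOH, DMSO/H2O, 90 °C; HCl to pH 2, extract; TFA, CH2Cl2, rt
Reagents that add atoms: potassium hydroxide, [K+].[OH-] (one oxygen of the lactone carboxyl)
Why: Both methyl esters are saponified; in acid the dihydropyran-3-carboxylic acid (a vinylogous carbonic half ester) is protonated at C3' and loses CO2, which removes the activating group, and the oxocarbenium ion at C2' is captured by the neighbouring benzoic acid in a reversible acyl ketalisation that should settle on the anomerically stabilised (S) spiro centre (lactone C–O axial, 6'-methyl equatorial).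

Step 8
Reactants: 13 (3S,6'R)-6,8-bis(benzyloxy)-5-bromo-6'-methyl-3',4',5',6'-tetrahydrospiro[isochromane-3,2'-pyran]-1-one
Product: 15 (3S,6'R)-6,8-bis(benzyloxy)-5-hydroxy-6'-methyl-3',4',5',6'-tetrahydrospiro[isochromane-3,2'-pyran]-1-one, via aryl boronate 14 (not isolated)
Conditions: pinacolborane, PdCl2(MeCN)2, SPhos, Et3N, 1,4-dioxane, 80 °C; then H2O2, NaHCO3, THF/H2O, 0 °C
Reagents that add atoms: pinacolborane, CC1(C)OBOC1(C)C (boron of 14 only); hydrogen peroxide, OO
Why: Miyaura borylation of the hindered, electron-rich bromide with a dialkylbiarylphosphine ligand and mild peroxide oxidation of the C–B bond give the phenol without acid or hydroxide, so the acyl ketal stays closed (a free o-hydroxybenzyl ketone would cyclise to a benzofuran in acid).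

Step 9
Reactants: 16 methyl 2-bromo-6-methylbenzoate
Product: 18 methyl 2-bromo-4-hydroxy-6-methylbenzoate, via aryl boronate 17 (not isolated)
Conditions: B2pin2, [Ir(OMe)(cod)]2 (cat.), 4,4'-di-tert-butyl-2,2'-bipyridine, THF, 80 °C; then Oxone (KHSO5), acetone/H2O, rt
Reagents that add atoms: bis(pinacolato)diboron, CC1(C)OB(OC1(C)C)B1OC(C)(C)C(C)(C)O1 (boron of 17 only); potassium peroxymonosulfate, [K+].[O-]S(=O)(=O)OO
Why: Sterically controlled iridium-catalysed C–H borylation takes the only ring C–H without an ortho substituent (C4), and oxidation of the boronate in the same flask gives the phenol; the C–Br bond is not touched.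

Step 10
Reactants: 18 methyl 2-bromo-4-hydroxy-6-methylbenzoate
Product: 19 methyl 2-bromo-4-methoxy-6-methylbenzoate
Conditions: MeI, K2CO3, acetone, 55 °C
Reagents that add atoms: iodomethane, CI
Why: Williamson O-methylation of the phenol.

Step 11
Reactants: 19 methyl 2-bromo-4-methoxy-6-methylbenzoate; 20 N-methoxy-N-methylhexanamide
Product: 21 methyl 2-bromo-4-methoxy-6-(2-oxoheptyl)benzoate
Conditions: LDA (1.1 equiv), THF, −78 °C; then 20; AcOH, −78 °C to rt
Reagents that add atoms: none
Why: Lateral lithiation of the o-toluate and Weinreb ketone synthesis; the benzylic anion adds only once because the chelated tetrahedral adduct lasts until work-up, which gives the 2-oxoheptyl chain.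

Step 12
Reactants: 21 methyl 2-bromo-4-methoxy-6-(2-oxoheptyl)benzoate
Product: 22 methyl 2-bromo-4-methoxy-6-[(2-pentyl-1,3-dioxolan-2-yl)methyl]benzoate
Conditions: 1,2-bis(trimethylsilyloxy)ethane, TMSOTf (cat.), CH2Cl2, −78 to −20 °C; Et3N
Reagents that add atoms: 1,2-bis(trimethylsilyloxy)ethane, C[Si](C)(C)OCCO[Si](C)(C)C
Why: Silyl triflate-catalysed ketalisation at low temperature masks the ketone, which would otherwise close on the neighbouring carboxyl derivative to an isocoumarin during the basic coupling and the lactonisation.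

Step 13
Reactants: 22 methyl 2-bromo-4-methoxy-6-[(2-pentyl-1,3-dioxolan-2-yl)methyl]benzoate
Product: 24 benzyl 2-bromo-4-methoxy-6-[(2-pentyl-1,3-dioxolan-2-yl)methyl]benzoate, via potassium carboxylate 23 (not isolated)
Conditions: KOSiMe3, THF, 60 °C; then BnBr, DMF, rt
Reagents that add atoms: benzyl bromide, BrCc1ccccc1
Why: The hindered methyl ester is cleaved by silanolate at the methyl carbon (SN2) and the carboxylate is O-benzylated in the same flask, so that the acid can later be freed by hydrogenolysis without acid or base.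

Step 14
Reactants: 15 (3S,6'R)-6,8-bis(benzyloxy)-5-hydroxy-6'-methyl-3',4',5',6'-tetrahydrospiro[isochromane-3,2'-pyran]-1-one; 24 benzyl 2-bromo-4-methoxy-6-[(2-pentyl-1,3-dioxolan-2-yl)methyl]benzoate
Product: 25 benzyl 2-{[(3S,6'R)-6,8-bis(benzyloxy)-6'-methyl-1-oxo-3',4',5',6'-tetrahydrospiro[isochromane-3,2'-pyran]-5-yl]oxy}-4-methoxy-6-[(2-pentyl-1,3-dioxolan-2-yl)methyl]benzoate
Conditions: CuI (10 mol%), picolinic acid (20 mol%), K3PO4, DMSO, 90 °C
Reagents that add atoms: none
Why: Copper-catalysed Ullmann diaryl ether synthesis; the bromide is activated by its ortho ester and the only free phenol of 15 is O5, which fixes the regiochemistry of the depsidone.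

Step 15
Reactants: 25 the diaryl ether named in step 14
Product: 26 2-{[(3S,6'R)-6,8-dihydroxy-6'-methyl-1-oxo-3',4',5',6'-tetrahydrospiro[isochromane-3,2'-pyran]-5-yl]oxy}-4-methoxy-6-[(2-pentyl-1,3-dioxolan-2-yl)methyl]benzoic acid
Conditions: H2 (1 atm), Pd/C, EtOAc, rt; filter and use at once
Reagents that add atoms: none
Why: Hydrogenolysis removes the benzyl ester and both benzyl ethers under neutral conditions; the ketal, the diaryl ether and the acyl ketal are inert, and the crude acid is carried on directly because it sits next to the ketal.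

Step 16
Reactants: 26 the hydroxy acid named in step 15
Product: 27 ethylene ketal of the target (2-pentyl-1,3-dioxolane in place of the ring A ketone; depsidone ring closed, 8-OH free)
Conditions: DCC, DMAP (cat.), CH2Cl2 (high dilution), 0 °C to rt
Reagents that add atoms: none
Why: Steglich-type lactonisation closes the seven-membered depsidone ester on the hydroxyl ortho to the ether oxygen (O6), the only one within reach; the chelated 8-OH is unreactive and the masked ketone cannot form an isocoumarin.

Step 17
Reactants: 27 the ketal named in step 16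
Product: 28 target CNP0301127.1
Conditions: 1 M HCl, THF, rt
Reagents that add atoms: water, O
Why: Mild aqueous acid hydrolyses the dioxolane to the ketone; the spiro acyl ketal is already the thermodynamic epimer and the aryl ester should be stable to dilute acid at room temperature.

**Compound list**
1 | methyl 2,4-dihydroxy-6-methylbenzoate | COC(=O)c1c(C)cc(O)cc1O | starting material
2 | methyl 2,4-bis(benzyloxy)-6-methylbenzoate | COC(=O)c1c(C)cc(OCc2ccccc2)cc1OCc1ccccc1 | intermediate
3 | methyl 4,6-bis(benzyloxy)-3-bromo-2-methylbenzoate | COC(=O)c1c(C)c(Br)c(OCc2ccccc2)cc1OCc1ccccc1 | intermediate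
4 | 2-[3,5-bis(benzyloxy)-2-bromo-6-(methoxycarbonyl)phenyl]acetic acid | COC(=O)c1c(CC(=O)O)c(Br)c(OCc2ccccc2)cc1OCc1ccccc1 | intermediate
5 | acyl Meldrum's acid of 4 (5-arylacetyl-2,2-dimethyl-1,3-dioxane-4,6-dione) | COC(=O)c1c(CC(=O)C2C(=O)OC(C)(C)OC2=O)c(Br)c(OCc2ccccc2)cc1OCc1ccccc1 | intermediate
6 | methyl 4-[3,5-bis(benzyloxy)-2-bromo-6-(methoxycarbonyl)phenyl]-3-oxobutanoate | COC(=O)CC(=O)Cc1c(Br)c(OCc2ccccc2)cc(OCc2ccccc2)c1C(=O)OC | intermediate
7 | (S)-butane-1,3-diol | C[C@H](O)CCO | starting material
8 | (4S)-4-methyl-1,3,2-dioxathiane 2-oxide (cyclic sulfite) | C[C@H]1CCOS(=O)O1 | intermediate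
9 | (4S)-4-methyl-1,3,2-dioxathiane 2,2-dioxide (cyclic sulfate) | C[C@H]1CCOS(=O)(=O)O1 | intermediate
10 | C-alkylated β-keto ester carrying the (S) secondary sulfate monoester, cesium salt | COC(=O)C(CC[C@H](C)OS(=O)(=O)[O-])C(=O)Cc1c(Br)c(OCc2ccccc2)cc(OCc2ccccc2)c1C(=O)OC.[Cs+] | intermediate
11 | methyl (6R)-2-{[3,5-bis(benzyloxy)-2-bromo-6-(methoxycarbonyl)phenyl]methyl}-6-methyl-5,6-dihydro-4H-pyran-3-carboxylate | COC(=O)C1=C(Cc2c(Br)c(OCc3ccccc3)cc(OCc3ccccc3)c2C(=O)OC)O[C@H](C)CC1 | intermediate
12 | (6R)-2-{[3,5-bis(benzyloxy)-2-bromo-6-carboxyphenyl]methyl}-6-methyl-5,6-dihydro-4H-pyran-3-carboxylic acid | OC(=O)C1=C(Cc2c(Br)c(OCc3ccccc3)cc(OCc3ccccc3)c2C(=O)O)O[C@H](C)CC1 | intermediate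
13 | (3S,6'R)-6,8-bis(benzyloxy)-5-bromo-6'-methyl-3',4',5',6'-tetrahydrospiro[isochromane-3,2'-pyran]-1-one | Brc1c(OCc2ccccc2)cc(OCc2ccccc2)c2c1C[C@]1(CCC[C@@H](C)O1)OC2=O | intermediate
14 | 5-(pinacolboryl) analogue of 13 | CC1(C)OB(OC1(C)C)c1c(OCc2ccccc2)cc(OCc2ccccc2)c2c1C[C@]1(CCC[C@@H](C)O1)OC2=O | intermediate
15 | (3S,6'R)-6,8-bis(benzyloxy)-5-hydroxy-6'-methyl-3',4',5',6'-tetrahydrospiro[isochromane-3,2'-pyran]-1-one | Oc1c(OCc2ccccc2)cc(OCc2ccccc2)c2c1C[C@]1(CCC[C@@H](C)O1)OC2=O | intermediate
16 | methyl 2-bromo-6-methylbenzoate | COC(=O)c1c(C)cccc1Br | starting material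
17 | methyl 2-bromo-6-methyl-4-(4,4,5,5-tetramethyl-1,3,2-dioxaborolan-2-yl)benzoate | COC(=O)c1c(C)cc(B2OC(C)(C)C(C)(C)O2)cc1Br | intermediate
18 | methyl 2-bromo-4-hydroxy-6-methylbenzoate | COC(=O)c1c(C)cc(O)cc1Br | intermediate
19 | methyl 2-bromo-4-methoxy-6-methylbenzoate | COC(=O)c1c(C)cc(OC)cc1Br | intermediate
20 | N-methoxy-N-methylhexanamide | CCCCCC(=O)N(C)OC | starting material
21 | methyl 2-bromo-4-methoxy-6-(2-oxoheptyl)benzoate | CCCCCC(=O)Cc1cc(OC)cc(Br)c1C(=O)OC | intermediate
22 | methyl 2-bromo-4-methoxy-6-[(2-pentyl-1,3-dioxolan-2-yl)methyl]benzoate | CCCCCC1(Cc2cc(OC)cc(Br)c2C(=O)OC)OCCO1 | intermediate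
23 | potassium 2-bromo-4-methoxy-6-[(2-pentyl-1,3-dioxolan-2-yl)methyl]benzoate | CCCCCC1(Cc2cc(OC)cc(Br)c2C(=O)[O-])OCCO1.[K+] | intermediate
24 | benzyl 2-bromo-4-methoxy-6-[(2-pentyl-1,3-dioxolan-2-yl)methyl]benzoate | CCCCCC1(Cc2cc(OC)cc(Br)c2C(=O)OCc2ccccc2)OCCO1 | intermediate
25 | benzyl 2-{[(3S,6'R)-6,8-bis(benzyloxy)-6'-methyl-1-oxo-3',4',5',6'-tetrahydrospiro[isochromane-3,2'-pyran]-5-yl]oxy}-4-methoxy-6-[(2-pentyl-1,3-dioxolan-2-yl)methyl]benzoate | CCCCCC1(Cc2cc(OC)cc(Oc3c(OCc4ccccc4)cc(OCc4ccccc4)c4c3C[C@]3(CCC[C@@H](C)O3)OC4=O)c2C(=O)OCc2ccccc2)OCCO1 | intermediate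
26 | 2-{[(3S,6'R)-6,8-dihydroxy-6'-methyl-1-oxo-3',4',5',6'-tetrahydrospiro[isochromane-3,2'-pyran]-5-yl]oxy}-4-methoxy-6-[(2-pentyl-1,3-dioxolan-2-yl)methyl]benzoic acid | CCCCCC1(Cc2cc(OC)cc(Oc3c(O)cc(O)c4c3C[C@]3(CCC[C@@H](C)O3)OC4=O)c2C(=O)O)OCCO1 | intermediate
27 | ethylene ketal of the target (depsidone closed, 8-OH free) | CCCCCC1(Cc2cc(OC)cc3c2C(=O)Oc2cc(O)c4c(c2O3)C[C@]2(CCC[C@@H](C)O2)OC4=O)OCCO1 | intermediate
28 | CNP0301127.1 (spiro centre S, 6'-methyl carbon R) | CCCCCC(=O)Cc1cc(OC)cc2c1C(=O)Oc1cc(O)c3c(c1O2)C[C@]1(CCC[C@@H](C)O1)OC3=O | target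

**Count**
Total steps: 17. Longest linear sequence: 11 steps (steps 1–4, 6–8 and 14–17).

**Steps most likely to fail**

Step 6. What may go wrong: the enolate of 6 may acylate itself on the neighbouring benzoate (Claisen or enol-lactone closure) faster than it is alkylated, or the secondary sulfate may be lost by elimination instead of O-closure. Fallback, from 3 back to 13: 3 is lithiated at the benzylic methyl with LDA as in step 3 and the anion is added to commercial (R)-6-methyltetrahydro-2H-pyran-2-one. Ring opening of the lactone gives methyl 4,6-bis(benzyloxy)-3-bromo-2-[(6R)-6-hydroxy-2-oxoheptyl]benzoate F1 (in equilibrium with its hemiketal). Warming F1 with TsOH in toluene should expel methanol and close it to 13 under the same thermodynamic control. This builds the tetrahydropyran from a preformed six-carbon lactone and forms the benzylic C–C bond instead.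

Step 8. What may go wrong: slow oxidative addition at the doubly ortho-substituted, electron-rich C–Br bond, with protodebromination taking over. Fallback, from 13 and 24 back to 25: the roles of the coupling partners are exchanged. The unhindered bromide 24 is borylated (B2pin2, PdCl2(dppf), KOAc, dioxane) to benzyl 4-methoxy-2-[(2-pentyl-1,3-dioxolan-2-yl)methyl]-6-(4,4,5,5-tetramethyl-1,3,2-dioxaborolan-2-yl)benzoate F2 and oxidised (H2O2, NaHCO3) to benzyl 2-hydroxy-4-methoxy-6-[(2-pentyl-1,3-dioxolan-2-yl)methyl]benzoate F3. F3 and bromide 13 are then joined by palladium-catalysed C–O coupling (Pd(OAc)2, tBuXPhos, K3PO4, toluene, 100 °C) to give 25, so that neither 14 nor 15 is needed.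

Step 14. What may go wrong: opening or ionisation of the acyl ketal beside the phenoxide at the coupling temperature, or poor turnover with the doubly ortho-substituted phenol. Fallback, from 15 and 23 back to 27: the ester bond is made first and the ether bond second. 15 is hydrogenolysed (H2, Pd/C) to (3S,6'R)-5,6,8-trihydroxy-6'-methyl-3',4',5',6'-tetrahydrospiro[isochromane-3,2'-pyran]-1-one F4. F4 is acylated with carboxylate 23 under Yamaguchi conditions at its most acidic and least hindered hydroxyl (O6, para to the lactone carbonyl) to give (3S,6'R)-5,8-dihydroxy-6'-methyl-1-oxo-3',4',5',6'-tetrahydrospiro[isochromane-3,2'-pyran]-6-yl 2-bromo-4-methoxy-6-[(2-pentyl-1,3-dioxolan-2-yl)methyl]benzoate F5. Intramolecular Ullmann etherification of F5 (CuI, picolinic acid, K3PO4, DMSO) between O5–H and the ring A bromide closes the seven-membered ring to 27; the 2,6-disubstituted benzoate should be slow to migrate between the two neighbouring oxygens.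

**Further compounds**
F1 | step 6 | methyl 4,6-bis(benzyloxy)-3-bromo-2-[(6R)-6-hydroxy-2-oxoheptyl]benzoate | C[C@@H](O)CCCC(=O)Cc1c(Br)c(OCc2ccccc2)cc(OCc2ccccc2)c1C(=O)OC
F2 | step 8 | benzyl 4-methoxy-2-[(2-pentyl-1,3-dioxolan-2-yl)methyl]-6-(4,4,5,5-tetramethyl-1,3,2-dioxaborolan-2-yl)benzoate | CCCCCC1(Cc2cc(OC)cc(B3OC(C)(C)C(C)(C)O3)c2C(=O)OCc2ccccc2)OCCO1
F3 | step 8 | benzyl 2-hydroxy-4-methoxy-6-[(2-pentyl-1,3-dioxolan-2-yl)methyl]benzoate | CCCCCC1(Cc2cc(OC)cc(O)c2C(=O)OCc2ccccc2)OCCO1
F4 | step 14 | (3S,6'R)-5,6,8-trihydroxy-6'-methyl-3',4',5',6'-tetrahydrospiro[isochromane-3,2'-pyran]-1-one | Oc1cc(O)c2c(c1O)C[C@]1(CCC[C@@H](C)O1)OC2=O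
F5 | step 14 | (3S,6'R)-5,8-dihydroxy-6'-methyl-1-oxo-3',4',5',6'-tetrahydrospiro[isochromane-3,2'-pyran]-6-yl 2-bromo-4-methoxy-6-[(2-pentyl-1,3-dioxolan-2-yl)methyl]benzoate | CCCCCC1(Cc2cc(OC)cc(Br)c2C(=O)Oc2cc(O)c3c(c2O)C[C@]2(CCC[C@@H](C)O2)OC3=O)OCCO1
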